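The cyclohexanone ring is disconnected into two three-carbon pieces across C3–C4 (ester-bearing carbon to side-chain-bearing carbon) and across the oxirane C–C bond C1–C6 (7-oxabicyclo[4.1.0]heptane locants). The key step exploits that ketone C2 is flanked by both carbons to be bonded (C1, C3), while C4 and C6 are 1,3-related through CH2-5, like the β- and carbonyl carbons of an enal. An amine-catalysed Michael/aldol-condensation/decarboxylation cascade between acyclic (2E)-4-bromopenta-2,4-dienal and tert-butyl 3-oxopentanoate forges both bonds (C1–C6 first as C=C), sets C4 and gives a carvone-type enone. Hydroxyl-directed epoxidation, enolate hydroxylation, tigloylation and carbonylative Stille coupling follow.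

Key step: step 3

Remark on the chemistry: the oxirane is closed from the alkene and not by a chloro-ketone (Darzens-type) variant of the same annulation, because the trans-diaxial closure of that variant would place the oxirane oxygen anti to the C4 substituent, whereas the target has it syn.

Step 1
Reactants: 1 acrolein (prop-2-enal)
Product: 3 2-bromoprop-2-enal, via 2,3-dibromopropanal 2 (not isolated)
Conditions: Br2, CH2Cl2, −78 °C to 0 °C; then Et3N, 0 °C
Reagents that add atoms: bromine, BrBr
Why: Bromine addition across the alkene followed by amine-mediated loss of HBr from the acidic α-position (bromination–dehydrobromination) should give the α-bromo enal.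

Step 2
Reactants: 3 2-bromoprop-2-enal; 4 (triphenylphosphoranylidene)acetaldehyde
Product: 5 (2E)-4-bromopenta-2,4-dienal
Conditions: CH2Cl2, 0 °C to rt, 3 in slight excess
Reagents that add atoms: none
Why: Wittig olefination with the formyl-stabilised ylide should be (E)-selective, and the conjugated product is less electrophilic than 3, which limits a second homologation.

Step 3
Reactants: 5 (2E)-4-bromopenta-2,4-dienal; 6 tert-butyl 3-oxopentanoate
Product: 9 (5R)-5-(1-bromoethenyl)-2-methylcyclohex-2-en-1-one, via Michael adduct 7 (not isolated), via cyclohexenone tert-butyl ester 8 (not isolated)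
Conditions: (S)-2-{bis[3,5-bis(trifluoromethyl)phenyl](trimethylsilyloxy)methyl}pyrrolidine (10 mol%), PhCO2H (10 mol%), toluene, 0 °C to rt; then p-TsOH·H2O (20 mol%), 80 °C, one pot
Reagents that add atoms: none
Why: Condensation of the secondary amine with 5 gives an (E)-iminium ion whose diaryl(silyloxy)methyl group blocks one face, so the doubly activated carbon of 6 adds to the enal β-carbon from the open face and sets the (R) centre (C5 of 9, C4 of the target) under catalyst control, and hydrolysis releases aldehyde 7. On acidification and warming the enol of the ethyl ketone attacks the aldehyde in a 6-(enolendo)-exo-trig aldol closure, dehydration gives the conjugated 2-methyl enone 8, and loss of 2-methylpropene and CO2 from the tert-butyl ester removes the activating group. The two new ring bonds are C5–C6 and C2–C3 of 9, which are C4–C3 and C6–C1 of the target bicycle. The closest known reaction type is the amine-catalysed Robinson-type [3+3] annulation of β-keto esters with enals to 5-substituted cyclohex-2-enones. The step needs 1,4- rather than 1,6-addition to the dienal, which the larger β-coefficient of the iminium LUMO and lone-pair donation from bromine into the terminal CH2 should secure, and it needs the carbon between the two carbonyl groups as the only nucleophile, which its acidity secures under these base-free conditions. Only the ketone CH2 can reach the aldehyde through a six-membered transition state, so the regiochemistry of ring closure and the position of the methyl group are unambiguous.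

Step 4
Reactants: 9 (5R)-5-(1-bromoethenyl)-2-methylcyclohex-2-en-1-one
Product: 10 (1R,5R)-5-(1-bromoethenyl)-2-methylcyclohex-2-en-1-ol
Conditions: NaBH4, CeCl3·7H2O, MeOH, −78 °C to −20 °C
Reagents that add atoms: none
Why: Luche 1,2-reduction with axial hydride delivery to the half-chair enone carrying a pseudo-equatorial C5 substituent should give the equatorial alcohol cis to the bromovinyl group, as with carvone-type enones.

Step 5
Reactants: 10 (1R,5R)-5-(1-bromoethenyl)-2-methylcyclohex-2-en-1-ol
Product: 11 (1R,2R,4S,6S)-4-(1-bromoethenyl)-1-methyl-7-oxabicyclo[4.1.0]heptan-2-ol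
Conditions: VO(acac)2 (3 mol%), t-BuOOH (in decane), CH2Cl2, 0 °C to rt
Reagents that add atoms: tert-butyl hydroperoxide, CC(C)(C)OO
Why: Vanadium-catalysed hydroxyl-directed epoxidation delivers oxygen to the allylic alkene on the face of the OH group, hence syn to the bromovinyl group, and leaves the electron-poor bromoalkene untouched.

Step 6
Reactants: 11 (1R,2R,4S,6S)-4-(1-bromoethenyl)-1-methyl-7-oxabicyclo[4.1.0]heptan-2-ol
Product: 12 (1S,4R,6S)-4-(1-bromoethenyl)-1-methyl-7-oxabicyclo[4.1.0]heptan-2-one
Conditions: Dess–Martin periodinane, NaHCO3, CH2Cl2, 0 °C to rt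
Reagents that add atoms: none
Why: Buffered Dess–Martin oxidation of the secondary epoxy alcohol should return the ketone without opening the oxirane or touching a stereocentre.

Step 7
Reactants: 12 (1S,4R,6S)-4-(1-bromoethenyl)-1-methyl-7-oxabicyclo[4.1.0]heptan-2-one
Product: 14 (1S,3S,4R,6S)-4-(1-bromoethenyl)-3-hydroxy-1-methyl-7-oxabicyclo[4.1.0]heptan-2-one, via sodium enolate 13 (not isolated)
Conditions: NaN(SiMe3)2, THF, −78 °C; then 2-(phenylsulfonyl)-3-phenyloxaziridine, −78 °C; sat. aq. NH4Cl
Reagents that add atoms: 2-(phenylsulfonyl)-3-phenyloxaziridine, O=S(=O)(c1ccccc1)N1OC1c1ccccc1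
Why: Only C3 can be deprotonated (C1 is quaternary), and oxygen transfer from the N-sulfonyloxaziridine to the enolate should occur on the face opposite both the adjacent bromovinyl group and the oxirane oxygen, giving the (3S) alcohol (enolate hydroxylation).

Step 8
Reactants: 14 (1S,3S,4R,6S)-4-(1-bromoethenyl)-3-hydroxy-1-methyl-7-oxabicyclo[4.1.0]heptan-2-one
Product: 15 (1S,3S,4R,6S)-4-(1-bromoethenyl)-1-methyl-2-oxo-7-oxabicyclo[4.1.0]heptan-3-yl (2E)-2-methylbut-2-enoate
Conditions: (E)-2-methylbut-2-enoyl chloride, pyridine, DMAP (cat.), CH2Cl2, 0 °C to rt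
Reagents that add atoms: (E)-2-methylbut-2-enoyl chloride (tigloyl chloride), C/C=C(\C)C(=O)Cl
Why: Nucleophile-catalysed acylation of the secondary α-hydroxy ketone should give the tiglate, whose (E)-geometry is configurationally stable, and the trans C3/C4 arrangement is the favoured one should C3 equilibrate.

Step 9
Reactants: 16 2-methylbut-3-yn-2-ol
Product: 17 (3E)-2-methyl-4-(tributylstannyl)but-3-en-2-ol
Conditions: Bu3SnH, AIBN (cat.), toluene, 85 °C
Reagents that add atoms: tributyltin hydride, CCCC[SnH](CCCC)CCCC
Why: Radical hydrostannation places tin on the terminal alkyne carbon, and reversible stannyl-radical addition should equilibrate the product to the (E)-vinylstannane.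

Step 10
Reactants: 15 (1S,3S,4R,6S)-4-(1-bromoethenyl)-1-methyl-2-oxo-7-oxabicyclo[4.1.0]heptan-3-yl (2E)-2-methylbut-2-enoate; 17 (3E)-2-methyl-4-(tributylstannyl)but-3-en-2-ol
Product: 18 (1S,3S,4S,6S)-4-[(4E)-6-hydroxy-6-methyl-3-oxohepta-1,4-dien-2-yl]-1-methyl-2-oxo-7-oxabicyclo[4.1.0]heptan-3-yl (2E)-2-methylbut-2-enoate
Conditions: Pd2(dba)3 (2.5 mol%), AsPh3 (20 mol%), CO (3 atm), N-methylpyrrolidone, 50 °C
Reagents that add atoms: carbon monoxide, [C-]#[O+]
Why: In this carbonylative Stille coupling, oxidative addition of the 1,1-disubstituted vinyl bromide to zerovalent palladium, CO insertion and transmetalation/reductive elimination with the (E)-vinylstannane (alkene geometry retained) should give the cross-conjugated dienone under neutral conditions that spare the epoxy ketone, the ester and the free tertiary alcohol.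

Compound list
1 | acrolein (prop-2-enal) | C=CC=O | starting material
2 | 2,3-dibromopropanal (racemic) | O=CC(Br)CBr | intermediate
3 | 2-bromoprop-2-enal | C=C(Br)C=O | intermediate
4 | (triphenylphosphoranylidene)acetaldehyde | O=CC=P(c1ccccc1)(c1ccccc1)c1ccccc1 | starting material
5 | (2E)-4-bromopenta-2,4-dienal | C=C(Br)/C=C/C=O | intermediate
6 | tert-butyl 3-oxopentanoate | CCC(=O)CC(=O)OC(C)(C)C | starting material
7 | tert-butyl (3R)-3-(1-bromoethenyl)-5-oxo-2-propanoylpentanoate (C2 epimers) | C=C(Br)[C@H](CC=O)C(C(=O)CC)C(=O)OC(C)(C)C | intermediate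
8 | tert-butyl (6R)-6-(1-bromoethenyl)-3-methyl-2-oxocyclohex-3-ene-1-carboxylate (C1 epimers) | C=C(Br)[C@@H]1CC=C(C)C(=O)C1C(=O)OC(C)(C)C | intermediate
9 | (5R)-5-(1-bromoethenyl)-2-methylcyclohex-2-en-1-one | C=C(Br)[C@@H]1CC=C(C)C(=O)C1 | intermediate
10 | (1R,5R)-5-(1-bromoethenyl)-2-methylcyclohex-2-en-1-ol | C=C(Br)[C@@H]1CC=C(C)[C@H](O)C1 | intermediate
11 | (1R,2R,4S,6S)-4-(1-bromoethenyl)-1-methyl-7-oxabicyclo[4.1.0]heptan-2-ol | C=C(Br)[C@@H]1C[C@@H]2O[C@]2(C)[C@H](O)C1 | intermediate
12 | (1S,4R,6S)-4-(1-bromoethenyl)-1-methyl-7-oxabicyclo[4.1.0]heptan-2-one | C=C(Br)[C@@H]1C[C@@H]2O[C@]2(C)C(=O)C1 | intermediate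
13 | sodium enolate of 12 (C2–C3 enolate) | C=C(Br)[C@@H]1C[C@@H]2O[C@]2(C)C([O-])=C1.[Na+] | intermediate
14 | (1S,3S,4R,6S)-4-(1-bromoethenyl)-3-hydroxy-1-methyl-7-oxabicyclo[4.1.0]heptan-2-one | C=C(Br)[C@@H]1C[C@@H]2O[C@]2(C)C(=O)[C@H]1O | intermediate
15 | (1S,3S,4R,6S)-4-(1-bromoethenyl)-1-methyl-2-oxo-7-oxabicyclo[4.1.0]heptan-3-yl (2E)-2-methylbut-2-enoate | C=C(Br)[C@@H]1C[C@@H]2O[C@]2(C)C(=O)[C@H]1OC(=O)/C(C)=C/C | intermediate
16 | 2-methylbut-3-yn-2-ol | C#CC(C)(C)O | starting material
17 | (3E)-2-methyl-4-(tributylstannyl)but-3-en-2-ol | CCCC[Sn](CCCC)(CCCC)/C=C/C(C)(C)O | intermediate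
18 | (1S,3S,4S,6S)-4-[(4E)-6-hydroxy-6-methyl-3-oxohepta-1,4-dien-2-yl]-1-methyl-2-oxo-7-oxabicyclo[4.1.0]heptan-3-yl (2E)-2-methylbut-2-enoate | C=C(C(=O)/C=C/C(C)(C)O)[C@@H]1C[C@@H]2O[C@]2(C)C(=O)[C@H]1OC(=O)/C(C)=C/C | target

Total step count: 10. Longest linear sequence: 9 steps (steps 1 to 8 and step 10); step 9 is a one-step branch.

Steps most likely to fail

1. Step 3. Conjugate addition may partition to the unsubstituted diene terminus (1,6-addition), the dienal may oligomerise under amine catalysis, and the Michael adduct may rest as a cyclic lactol and dehydrate to a pyran instead of closing by aldol reaction. The fallback sets out from 4 and 6 and comes back at 9; it keeps the annulation but carries the side-chain handle as a silyl-capped alkyne. Wittig olefination of commercial 3-(trimethylsilyl)prop-2-ynal with 4 (CH2Cl2, rt) should give (2E)-5-(trimethylsilyl)pent-2-en-4-ynal F1, whose alkyne terminus is closed to nucleophiles. The same one-pot annulation with 6 (the (S)-pyrrolidine catalyst of step 3, PhCO2H, toluene; then p-TsOH·H2O, 80 °C) should pass through the Michael adduct tert-butyl (3R)-5-oxo-2-propanoyl-3-[(trimethylsilyl)ethynyl]pentanoate F2 and the cyclised ester tert-butyl (6R)-3-methyl-2-oxo-6-[(trimethylsilyl)ethynyl]cyclohex-3-ene-1-carboxylate F3 to (5R)-2-methyl-5-[(trimethylsilyl)ethynyl]cyclohex-2-en-1-one F4. K2CO3 in MeOH at 0 °C should remove silicon to give (5R)-5-ethynyl-2-methylcyclohex-2-en-1-one F5. syn-Bromoboration of the terminal alkyne with B-bromo-9-borabicyclo[3.3.1]nonane (CH2Cl2, 0 °C) should give 9-[(Z)-2-bromo-2-[(1R)-4-methyl-5-oxocyclohex-3-en-1-yl]ethenyl]-9-borabicyclo[3.3.1]nonane F6, and protodeboronation with acetic acid should deliver 9 (net Markovnikov hydrobromination).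

2. Step 10. Oxidative addition of the vinyl bromide may be slow, direct coupling without CO insertion may compete, and zerovalent palladium may isomerise the epoxy ketone on prolonged heating. The fallback sets out from 15 and 17 and comes back at 18; it replaces the carbonylation by a 1,2-addition followed by oxidation. Tin–lithium exchange on 17 (MeLi, then n-BuLi, THF, −78 °C) and formylation with DMF should give (2E)-4-hydroxy-4-methylpent-2-enal F7. Nozaki–Hiyama–Kishi coupling of 15 with F7 (CrCl2, catalytic NiCl2, DMF, rt), which is selective for aldehydes over ketones and esters, should give (1S,3S,4S,6S)-4-[(4E)-3,6-dihydroxy-6-methylhepta-1,4-dien-2-yl]-1-methyl-2-oxo-7-oxabicyclo[4.1.0]heptan-3-yl (2E)-2-methylbut-2-enoate F8 as a mixture of carbinol epimers. MnO2 (CH2Cl2, rt) should then oxidise the secondary bis-allylic alcohol selectively to 18. The exposure of the epoxy ketone to the chromium reductant is the weak point of this alternative.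

3. Step 7. Facial discrimination in the oxygen transfer may be insufficient, the enolate may add to the sulfonimine by-product, and the base may open the oxirane. The fallback sets out from 12 and comes back at 14; it avoids a free enolate. Soft enolisation of 12 with Me3SiOTf and Et3N (CH2Cl2, 0 °C) should give {[(1S,4R,6S)-4-(1-bromoethenyl)-1-methyl-7-oxabicyclo[4.1.0]hept-2-en-2-yl]oxy}trimethylsilane F9. Epoxidation with dimethyldioxirane (acetone, −40 °C) should give the 2,3-epoxide of this enol ether F10 (new oxirane anti to the bromovinyl group and to the existing oxirane), which should collapse to 14 on work-up with citric acid in MeOH (Rubottom oxidation).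

Further compounds
F1 | step 3 | (2E)-5-(trimethylsilyl)pent-2-en-4-ynal | C[Si](C)(C)C#C/C=C/C=O
F2 | step 3 | tert-butyl (3R)-5-oxo-2-propanoyl-3-[(trimethylsilyl)ethynyl]pentanoate (C2 epimers) | C[Si](C)(C)C#C[C@H](CC=O)C(C(=O)CC)C(=O)OC(C)(C)C
F3 | step 3 | tert-butyl (6R)-3-methyl-2-oxo-6-[(trimethylsilyl)ethynyl]cyclohex-3-ene-1-carboxylate (C1 epimers) | C[Si](C)(C)C#C[C@@H]1CC=C(C)C(=O)C1C(=O)OC(C)(C)C
F4 | step 3 | (5R)-2-methyl-5-[(trimethylsilyl)ethynyl]cyclohex-2-en-1-one | C[Si](C)(C)C#C[C@@H]1CC=C(C)C(=O)C1
F5 | step 3 | (5R)-5-ethynyl-2-methylcyclohex-2-en-1-one | C#C[C@@H]1CC=C(C)C(=O)C1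
F6 | step 3 | 9-[(Z)-2-bromo-2-[(1R)-4-methyl-5-oxocyclohex-3-en-1-yl]ethenyl]-9-borabicyclo[3.3.1]nonane | B1(C2CCCC1CCC2)/C=C(\Br)[C@@H]1CC=C(C)C(=O)C1
F7 | step 10 | (2E)-4-hydroxy-4-methylpent-2-enal | CC(C)(O)/C=C/C=O
F8 | step 10 | (1S,3S,4S,6S)-4-[(4E)-3,6-dihydroxy-6-methylhepta-1,4-dien-2-yl]-1-methyl-2-oxo-7-oxabicyclo[4.1.0]heptan-3-yl (2E)-2-methylbut-2-enoate (carbinol epimers) | C=C(C(O)/C=C/C(C)(C)O)[C@@H]1C[C@@H]2O[C@]2(C)C(=O)[C@H]1OC(=O)/C(C)=C/C
F9 | step 7 | {[(1S,4R,6S)-4-(1-bromoethenyl)-1-methyl-7-oxabicyclo[4.1.0]hept-2-en-2-yl]oxy}trimethylsilane | C=C(Br)[C@@H]1C[C@@H]2O[C@]2(C)C(O[Si](C)(C)C)=C1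
F10 | step 7 | 2,3-epoxide of F9 (2-trimethylsilyloxy bis-oxirane, new oxirane anti to the bromovinyl group) | C=C(Br)[C@@H]1C[C@@H]2O[C@]2(C)[C@@]3(O[Si](C)(C)C)O[C@@H]13
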